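**Retrosynthetic overview**

1. Feature: ring A, the trioxygenated benzene ring (C1 bears the benzoyl group, C2/C4/C6 bear oxygen, C3 bears side-chain carbon C1', C5 is CH). C3 lies between two oxygenated carbons and the oxygens alternate, which is the pattern left when an alkoxyalkyne carrying the chain is spliced into a 3-alkoxycyclobutenone.
2. Endgame: target 24 ⇐ acid removal of MOM and TBS ⇐ thiolate de-ethylation ⇐ C1–C(=O) bond by ortho-lithiation and Weinreb benzoylation of MOM ether 19 (the phenyl ring arrives intact).
3. Ring A (the only ring that is built) ⇐ Danheiser benzannulation of 3-ethoxycyclobutenone 13 with ynol ether 12: new bonds C2–C3 and C4–C5, closure at C1–C2 by six-electron electrocyclisation.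
4. 12 ⇐ (S)-vinyl epoxide 8 + lithium ethoxyacetylide (C3–C1' bond); 8 ⇐ CBS reduction of chloromethyl enone 6 (sets C2') ⇐ Shapiro vinyllithium from sulcatone + chloroacetyl Weinreb amide.

Key step: step 7

Remark: lithiation in step 9 at either free ring CH would lead to the same target after full deprotection, because all three ring oxygens end as OH; the route is written for the CH between OMOM and OEt, the position the MOM group should favour.

**Route**

Step 1
Reactants: 1 6-methylhept-5-en-2-one (sulcatone); 2 2,4,6-triisopropylbenzenesulfonohydrazide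
Product: 3 (E)-N'-(6-methylhept-5-en-2-ylidene)-2,4,6-triisopropylbenzenesulfonohydrazide
Conditions: MeOH, conc. HCl (cat.), rt
Reagents that add atoms: none
Why: Acid-catalysed hydrazone formation from a methyl ketone should proceed cleanly at room temperature, and the trisyl group is chosen because it resists ortho-lithiation in the Shapiro reaction that follows.

Step 2
Reactants: 3 trisylhydrazone; 4 2-chloro-N-methoxy-N-methylacetamide
Product: 6 1-chloro-7-methyl-3-methylideneoct-6-en-2-one, via vinyllithium 5 (not isolated)
Conditions: n-BuLi (2.05 equiv), THF, –78 → 0 °C; then 4, –78 °C; 1 M HCl, –78 → 0 °C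
Reagents that add atoms: none
Why: Shapiro reaction (trisylhydrazone variant): double deprotonation at the α-methyl group syn to the sulfonamide nitrogen, then loss of sulfinate and N2, should give the 2-lithio-1-alkene, which the Weinreb amide acylates once through its chelated tetrahedral intermediate to give the chloromethyl ketone.

Step 3
Reactants: 6 1-chloro-7-methyl-3-methylideneoct-6-en-2-one
Product: 7 (2S)-1-chloro-7-methyl-3-methylideneoct-6-en-2-ol
Conditions: (S)-2-methyl-CBS-oxazaborolidine (0.15 equiv), catecholborane (1.5 equiv), toluene, –78 °C; MeOH quench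
Reagents that add atoms: none
Why: Corey–Bakshi–Shibata reduction, in which the ketone binds to the catalyst boron with the α-branched alkenyl group as the large substituent and CH2Cl as the small one, so that hydride from the coordinated borane should add to the face giving the (S)-chlorohydrin (the same sense as phenacyl chloride with the (S)-catalyst), while catecholborane at low temperature leaves both olefins untouched.

Step 4
Reactants: 7 (2S)-1-chloro-7-methyl-3-methylideneoct-6-en-2-ol
Product: 8 (2S)-2-(6-methylhepta-1,5-dien-2-yl)oxirane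
Conditions: K2CO3, MeOH, 0 °C → rt
Reagents that add atoms: none
Why: Intramolecular Williamson displacement of the primary chloride by the alkoxide should close the epoxide without touching the stereocentre, so the configuration is retained.

Step 5
Reactants: 8 (2S)-2-(6-methylhepta-1,5-dien-2-yl)oxirane; 9 ethoxyethyne
Product: 11 (4R)-1-ethoxy-9-methyl-5-methylidenedec-8-en-1-yn-4-ol, via lithium ethoxyacetylide 10 (not isolated)
Conditions: 9 (2 equiv), n-BuLi (1.9 equiv), THF, –78 °C; BF3·OEt2 (2 equiv); then 8, –78 °C; sat. aq. NaHCO3 quench; Et3N-buffered silica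
Reagents that add atoms: none
Why: Yamaguchi–Hirao alkynylation, in which the alkynyl–BF3 ate species should open the activated monosubstituted epoxide by SN2 attack at the unhindered CH2 terminus, leaving the carbinol centre untouched (its descriptor changes from S to R only through the priority change).

Step 6
Reactants: 11 (4R)-1-ethoxy-9-methyl-5-methylidenedec-8-en-1-yn-4-ol
Product: 12 (R)-tert-butyl[(1-ethoxy-9-methyl-5-methylidenedec-8-en-1-yn-4-yl)oxy]dimethylsilane
Conditions: TBSCl, imidazole, DMAP (cat.), DMF, 0 °C → rt
Reagents that add atoms: tert-butyldimethylsilyl chloride, CC(C)(C)[Si](C)(C)Cl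
Why: Silylation of the secondary alcohol under buffered basic conditions should preserve the acid-sensitive ynol ether and removes the hydroxyl group that would otherwise add to the ynol ether or to a ketene in step 7.

Step 7
Reactants: 12 (R)-tert-butyl[(1-ethoxy-9-methyl-5-methylidenedec-8-en-1-yn-4-yl)oxy]dimethylsilane; 13 3-ethoxycyclobut-2-en-1-one
Product: 18 2-[(2R)-2-(tert-butyldimethylsilyloxy)-7-methyl-3-methylideneoct-6-en-1-yl]-3,5-diethoxyphenol, via vinylketene 14 (not isolated), via vinylcyclobutenone 15 (not isolated), via dienylketene 16 (not isolated), via cyclohexadienone 17 (not isolated)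
Conditions: 13 (1.5 equiv, in portions), toluene, 80 °C then 100 °C, sealed tube, argon
Reagents that add atoms: none
Why: Danheiser benzannulation: on heating, 13 should open by reversible four-electron electrocyclic cleavage of its C(=O)–CH2 bond (future C2–C1) to vinylketene 14, which ynol ether 12 traps in a [2+2] cycloaddition to give vinylcyclobutenone 15 with the new bonds C2–C3 and C5–C4. A second four-electron opening of 15 (cleaving C2–C5) gives dienylketene 16, whose six-electron disrotatory electrocyclisation re-forms C1–C2 and closes ring A as cyclohexadienone 17, which tautomerises to phenol 18. The closest known reaction type is the thermal benzannulation of cyclobutenones with alkoxyalkynes to resorcinol monoethers; the less-tested element is a 3-alkoxycyclobutenone as the vinylketene source. No stereocentre is created in the product (the sp3 ring carbon of 15 is transient), and the silylated C2' centre is remote from all bond-forming events and should not epimerise under neutral thermal conditions. The selectivity needed is the regiochemistry of the ketene–alkyne [2+2] step, secured by the polarisation of the ynol ether: its nucleophilic β-carbon (future C3, bearing the chain) bonds to the electrophilic ketene carbonyl carbon (future C2), which places the chain between two oxygenated carbons. The ynol ether must also outlast its own retro-ene loss of ethylene, which is why the temperature is held at 80–100 °C and 13 is used in excess.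

Step 8
Reactants: 18 2-[(2R)-2-(tert-butyldimethylsilyloxy)-7-methyl-3-methylideneoct-6-en-1-yl]-3,5-diethoxyphenol
Product: 19 tert-butyl({(2R)-1-[2,4-diethoxy-6-(methoxymethoxy)phenyl]-7-methyl-3-methylideneoct-6-en-2-yl}oxy)dimethylsilane
Conditions: NaH, MOMCl, THF/DMF, 0 °C → rt
Reagents that add atoms: chloromethyl methyl ether, COCCl
Why: Williamson O-alkylation of the sodium phenoxide should install the MOM group, which is the strongest ortho-director on the ring for step 9 and is removable under the final mild acid conditions.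

Step 9
Reactants: 19 MOM ether; 20 N-methoxy-N-methylbenzamide
Product: 22 {3-[(2R)-2-(tert-butyldimethylsilyloxy)-7-methyl-3-methylideneoct-6-en-1-yl]-4,6-diethoxy-2-(methoxymethoxy)phenyl}(phenyl)methanone, via aryllithium 21 (not isolated)
Conditions: n-BuLi (1.2 equiv), TMEDA, THF, 0 °C; then 20, –78 → 0 °C; H2O quench
Reagents that add atoms: none
Why: Directed ortho-metalation should remove the ring hydrogen flanked by OMOM and OEt (cooperative coordination, MOM the stronger director), and the aryllithium is acylated once by the Weinreb amide through its chelated tetrahedral intermediate to give the benzophenone.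

Step 10
Reactants: 22 diethoxy benzophenone
Product: 23 {3-[(2R)-2-(tert-butyldimethylsilyloxy)-7-methyl-3-methylideneoct-6-en-1-yl]-4,6-dihydroxy-2-(methoxymethoxy)phenyl}(phenyl)methanone
Conditions: NaSEt (8 equiv), DMF, 130 °C, argon; then dilute aq. HCl to pH 5–6, 0 °C
Reagents that add atoms: none
Why: SN2 dealkylation of aryl ethyl ethers by thiolate in a dipolar aprotic solvent should be helped by the ortho and para benzoyl group, which stabilises the departing phenoxides, while the unactivated alkenes are inert to this soft nucleophile and any early loss of the silyl or MOM group is harmless because both are removed in step 11.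

Step 11
Reactants: 23 dihydroxy benzophenone
Product: 24 {2,4,6-trihydroxy-3-[(2R)-2-hydroxy-7-methyl-3-methylideneoct-6-en-1-yl]phenyl}(phenyl)methanone (target)
Conditions: HCl (cat., 1.25 M in MeOH), MeOH, 0 °C → rt
Reagents that add atoms: none
Why: Acid-catalysed acetal exchange of the aryl MOM ether (activated by the ortho carbonyl) and methanolysis of the secondary silyl ether should both proceed under dilute acid at room temperature, conditions too mild to ionise the allylic alcohol or protonate the olefins, so the C2' configuration is retained.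

**Compound list**

1 | 6-methylhept-5-en-2-one (sulcatone) | CC(=O)CCC=C(C)C | starting material
2 | 2,4,6-triisopropylbenzenesulfonohydrazide | CC(C)c1cc(C(C)C)c(S(=O)(=O)NN)c(C(C)C)c1 | starting material
3 | (E)-N'-(6-methylhept-5-en-2-ylidene)-2,4,6-triisopropylbenzenesulfonohydrazide | C/C(CCC=C(C)C)=N\NS(=O)(=O)c1c(C(C)C)cc(C(C)C)cc1C(C)C | intermediate
4 | 2-chloro-N-methoxy-N-methylacetamide | CON(C)C(=O)CCl | starting material
5 | (6-methylhepta-1,5-dien-2-yl)lithium | [Li]C(=C)CCC=C(C)C | intermediate
6 | 1-chloro-7-methyl-3-methylideneoct-6-en-2-one | C=C(CCC=C(C)C)C(=O)CCl | intermediate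
7 | (2S)-1-chloro-7-methyl-3-methylideneoct-6-en-2-ol | C=C(CCC=C(C)C)[C@H](O)CCl | intermediate
8 | (2S)-2-(6-methylhepta-1,5-dien-2-yl)oxirane | C=C(CCC=C(C)C)[C@H]1CO1 | intermediate
9 | ethoxyethyne | CCOC#C | starting material
10 | lithium ethoxyacetylide | [Li]C#COCC | intermediate
11 | (4R)-1-ethoxy-9-methyl-5-methylidenedec-8-en-1-yn-4-ol | C=C(CCC=C(C)C)[C@H](O)CC#COCC | intermediate
12 | (R)-tert-butyl[(1-ethoxy-9-methyl-5-methylidenedec-8-en-1-yn-4-yl)oxy]dimethylsilane | C=C(CCC=C(C)C)[C@H](O[Si](C)(C)C(C)(C)C)CC#COCC | intermediate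
13 | 3-ethoxycyclobut-2-en-1-one | CCOC1=CC(=O)C1 | starting material
14 | 3-ethoxybuta-1,3-dien-1-one (vinylketene) | C=C(OCC)C=C=O | intermediate
15 | 3-ethoxy-4-(1-ethoxyethenyl)-2-[(2R)-2-(tert-butyldimethylsilyloxy)-7-methyl-3-methylideneoct-6-en-1-yl]cyclobut-2-en-1-one (mixture at the ring sp3 carbon) | C=C(CCC=C(C)C)[C@H](O[Si](C)(C)C(C)(C)C)CC1=C(OCC)C(C(=C)OCC)C1=O | intermediate
16 | (3E)-3,5-diethoxy-2-[(2R)-2-(tert-butyldimethylsilyloxy)-7-methyl-3-methylideneoct-6-en-1-yl]hexa-1,3,5-trien-1-one (dienylketene) | C=C(CCC=C(C)C)[C@H](O[Si](C)(C)C(C)(C)C)CC(=C=O)/C(OCC)=C\C(=C)OCC | intermediate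
17 | 3,5-diethoxy-2-[(2R)-2-(tert-butyldimethylsilyloxy)-7-methyl-3-methylideneoct-6-en-1-yl]cyclohexa-2,4-dien-1-one | C=C(CCC=C(C)C)[C@H](O[Si](C)(C)C(C)(C)C)CC1=C(OCC)C=C(OCC)CC1=O | intermediate
18 | 2-[(2R)-2-(tert-butyldimethylsilyloxy)-7-methyl-3-methylideneoct-6-en-1-yl]-3,5-diethoxyphenol | C=C(CCC=C(C)C)[C@H](O[Si](C)(C)C(C)(C)C)Cc1c(O)cc(OCC)cc1OCC | intermediate
19 | tert-butyl({(2R)-1-[2,4-diethoxy-6-(methoxymethoxy)phenyl]-7-methyl-3-methylideneoct-6-en-2-yl}oxy)dimethylsilane | C=C(CCC=C(C)C)[C@H](O[Si](C)(C)C(C)(C)C)Cc1c(OCOC)cc(OCC)cc1OCC | intermediate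
20 | N-methoxy-N-methylbenzamide | CON(C)C(=O)c1ccccc1 | starting material
21 | {3-[(2R)-2-(tert-butyldimethylsilyloxy)-7-methyl-3-methylideneoct-6-en-1-yl]-4,6-diethoxy-2-(methoxymethoxy)phenyl}lithium | C=C(CCC=C(C)C)[C@H](O[Si](C)(C)C(C)(C)C)Cc1c(OCOC)c([Li])c(OCC)cc1OCC | intermediate
22 | {3-[(2R)-2-(tert-butyldimethylsilyloxy)-7-methyl-3-methylideneoct-6-en-1-yl]-4,6-diethoxy-2-(methoxymethoxy)phenyl}(phenyl)methanone | C=C(CCC=C(C)C)[C@H](O[Si](C)(C)C(C)(C)C)Cc1c(OCOC)c(C(=O)c2ccccc2)c(OCC)cc1OCC | intermediate
23 | {3-[(2R)-2-(tert-butyldimethylsilyloxy)-7-methyl-3-methylideneoct-6-en-1-yl]-4,6-dihydroxy-2-(methoxymethoxy)phenyl}(phenyl)methanone | C=C(CCC=C(C)C)[C@H](O[Si](C)(C)C(C)(C)C)Cc1c(OCOC)c(C(=O)c2ccccc2)c(O)cc1O | intermediate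
24 | {2,4,6-trihydroxy-3-[(2R)-2-hydroxy-7-methyl-3-methylideneoct-6-en-1-yl]phenyl}(phenyl)methanone | C=C(CCC=C(C)C)[C@H](O)Cc1c(O)cc(O)c(C(=O)c2ccccc2)c1O | target

**Step count and risks**

Total steps: 11. Longest linear sequence: 11 steps (1 → 24).

Steps most likely to fail:

1. Step 7 (benzannulation). The ynol ether may be consumed by retro-ene loss of ethylene, giving a ketene that captures a second alkyne, before the vinylogous-ester cyclobutenone has opened. The product phenol may also be O-acylated by excess vinylketene, which a K2CO3/MeOH treatment of the crude would reverse. If the ring construction itself does not proceed, ring A would be taken ready-made. The fallback sets out from epoxide 8: commercial 3,5-diethoxyphenol F1 is converted with NaH and MOMCl into 1,3-diethoxy-5-(methoxymethoxy)benzene F2, which n-BuLi in THF at 0 °C lithiates between OMOM and OEt to give [2,4-diethoxy-6-(methoxymethoxy)phenyl]lithium F3. This aryllithium opens 8 at its CH2 terminus in the presence of BF3·OEt2 at –78 °C to give (2R)-1-[2,4-diethoxy-6-(methoxymethoxy)phenyl]-7-methyl-3-methylideneoct-6-en-2-ol F4, and silylation with TBSCl and imidazole then gives 19, where the route is rejoined for steps 9 to 11.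

2. Step 10 (double de-ethylation). The second dealkylation may stall once the first phenoxide has formed, and prolonged heating with thiolate may bring loss of the silyl group or base-induced degradation of the side chain. The fallback avoids ethyl ethers altogether and sets out from epoxide 8: phloroglucinol F5 is converted with NaH and MOMCl in DMF into 1,3,5-tris(methoxymethoxy)benzene F6, lithiated with n-BuLi in THF at 0 °C to [2,4,6-tris(methoxymethoxy)phenyl]lithium F7, and this opens 8 under BF3·OEt2 at –78 °C to give (2R)-7-methyl-3-methylidene-1-[2,4,6-tris(methoxymethoxy)phenyl]oct-6-en-2-ol F8. TBSCl and imidazole give the silyl ether F9, a second lithiation with n-BuLi and TMEDA gives the aryllithium F10, and acylation with 20 gives the tris-MOM benzophenone F11. The conditions of step 11 (HCl in MeOH) then remove all four protecting groups and give 24 directly, where the route is rejoined.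

3. Step 5 (epoxide opening). Under Lewis acid activation the alkynyl nucleophile may attack the allylic epoxide carbon or add in SN2' fashion instead of at the CH2 terminus, and the γ-hydroxy ynol ether may cyclise by acid-triggered addition of its hydroxyl group during isolation. The fallback fixes the regiochemistry through the carbon skeleton of the chlorohydrin and sets out from 7: TBSCl and imidazole give tert-butyl{[(2S)-1-chloro-7-methyl-3-methylideneoct-6-en-2-yl]oxy}dimethylsilane F12, a Finkelstein exchange with NaI in butanone at reflux gives tert-butyl{[(2S)-1-iodo-7-methyl-3-methylideneoct-6-en-2-yl]oxy}dimethylsilane F13, and alkylation of lithium ethoxyacetylide 10 with F13 in THF/HMPA (–78 °C → rt) gives 12 directly, where the route is rejoined with no free hydroxy ynol ether ever handled.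

**Further compounds**

F1 | step 7 | 3,5-diethoxyphenol | CCOc1cc(O)cc(OCC)c1
F2 | step 7 | 1,3-diethoxy-5-(methoxymethoxy)benzene | CCOc1cc(OCC)cc(OCOC)c1
F3 | step 7 | [2,4-diethoxy-6-(methoxymethoxy)phenyl]lithium | CCOc1cc(OCC)c([Li])c(OCOC)c1
F4 | step 7 | (2R)-1-[2,4-diethoxy-6-(methoxymethoxy)phenyl]-7-methyl-3-methylideneoct-6-en-2-ol | C=C(CCC=C(C)C)[C@H](O)Cc1c(OCOC)cc(OCC)cc1OCC
F5 | step 10 | phloroglucinol (benzene-1,3,5-triol) | Oc1cc(O)cc(O)c1
F6 | step 10 | 1,3,5-tris(methoxymethoxy)benzene | COCOc1cc(OCOC)cc(OCOC)c1
F7 | step 10 | [2,4,6-tris(methoxymethoxy)phenyl]lithium | COCOc1cc(OCOC)c([Li])c(OCOC)c1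
F8 | step 10 | (2R)-7-methyl-3-methylidene-1-[2,4,6-tris(methoxymethoxy)phenyl]oct-6-en-2-ol | C=C(CCC=C(C)C)[C@H](O)Cc1c(OCOC)cc(OCOC)cc1OCOC
F9 | step 10 | tert-butyldimethyl({(2R)-7-methyl-3-methylidene-1-[2,4,6-tris(methoxymethoxy)phenyl]oct-6-en-2-yl}oxy)silane | C=C(CCC=C(C)C)[C@H](O[Si](C)(C)C(C)(C)C)Cc1c(OCOC)cc(OCOC)cc1OCOC
F10 | step 10 | {3-[(2R)-2-(tert-butyldimethylsilyloxy)-7-methyl-3-methylideneoct-6-en-1-yl]-2,4,6-tris(methoxymethoxy)phenyl}lithium | C=C(CCC=C(C)C)[C@H](O[Si](C)(C)C(C)(C)C)Cc1c(OCOC)cc(OCOC)c([Li])c1OCOC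
F11 | step 10 | {3-[(2R)-2-(tert-butyldimethylsilyloxy)-7-methyl-3-methylideneoct-6-en-1-yl]-2,4,6-tris(methoxymethoxy)phenyl}(phenyl)methanone | C=C(CCC=C(C)C)[C@H](O[Si](C)(C)C(C)(C)C)Cc1c(OCOC)cc(OCOC)c(C(=O)c2ccccc2)c1OCOC
F12 | step 5 | tert-butyl{[(2S)-1-chloro-7-methyl-3-methylideneoct-6-en-2-yl]oxy}dimethylsilane | C=C(CCC=C(C)C)[C@H](O[Si](C)(C)C(C)(C)C)CCl
F13 | step 5 | tert-butyl{[(2S)-1-iodo-7-methyl-3-methylideneoct-6-en-2-yl]oxy}dimethylsilane | C=C(CCC=C(C)C)[C@H](O[Si](C)(C)C(C)(C)C)CI
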